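**Plan**

- Cuts: first the O1–C2 bond of the outer dihydrofuran, then C2–C3 (aldol). The ring B CH2–CO unit is traced back to an allyl group. O1'–C2' and C2'–C3' of the inner dihydrofuran are cut the same way.
- Forward: a ring C arylacetyl imide and 5-allyl-O-benzylvanillin are joined by aldol, reduced, and closed under acid to the inner furan. The allyl group is then cut down to a second arylacetyl imide, which is joined to O-benzylvanillin, reduced, debenzylated and closed to the outer furan last.
- Stereochemistry: C3' and C3 come from (R)-4-benzyl-2-oxazolidinone in two boron syn aldols. C2' and C2 are set by reversible, trans-selective ring closure, each steered by its fixed neighbour.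
- Enabling feature: C2 is bonded to O1 and is benzylic to ring A, para to the free 4-hydroxyl. The C2–O bond therefore ionises reversibly to a ring A para-quinone methide while C3 is untouched.

Key step: step 20

Remark: C2/C3/O1 denote the outer dihydrofuran (ring A on C2), C2'/C3'/O1' the inner one, ring B the central arene and ring C the arene with the hydroxypropyl chain; the seco precursor is written as the (1R,2S) diol that the syn aldol delivers, and its C2 epimer would converge on the same product; compounds 1, 8, 11 and 26 are purchased.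

**Route**

Step 1
Reactants: 1 methyl 3-(4-hydroxy-3-methoxyphenyl)propanoate (methyl dihydroferulate)
Product: 2 methyl 3-[3-methoxy-4-(prop-2-enyloxy)phenyl]propanoate
Conditions: allyl bromide, K2CO3, acetone, reflux
Reagents that add atoms: allyl bromide, C=CCBr
Why: Williamson ether synthesis on the phenoxide with a reactive allylic bromide; the methyl ester is inert to carbonate in acetone.

Step 2
Reactants: 2 methyl 3-[3-methoxy-4-(prop-2-enyloxy)phenyl]propanoate
Product: 3 methyl 3-[4-hydroxy-3-methoxy-5-(prop-2-enyl)phenyl]propanoate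
Conditions: N,N-diethylaniline, 200 °C
Reagents that add atoms: none
Why: Aromatic Claisen rearrangement; the only free ortho position takes the allyl group and the dienone tautomerises to the phenol.

Step 3
Reactants: 3 methyl 3-[4-hydroxy-3-methoxy-5-(prop-2-enyl)phenyl]propanoate
Product: 4 methyl 3-[3-methoxy-4-(methoxymethoxy)-5-(prop-2-enyl)phenyl]propanoate
Conditions: MOMCl, iPr2NEt, CH2Cl2, 0 °C → rt
Reagents that add atoms: chloromethyl methyl ether, COCCl
Why: O-alkylation of the phenol to its methoxymethyl acetal, which tolerates the oxidations, the boron aldol and hydride and leaves under the acid of step 12.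

Step 4
Reactants: 4 methyl 3-[3-methoxy-4-(methoxymethoxy)-5-(prop-2-enyl)phenyl]propanoate
Product: 6 methyl 3-[3-methoxy-4-(methoxymethoxy)-5-(2-oxoethyl)phenyl]propanoate, via vicinal diol 5 (not isolated)
Conditions: OsO4 (cat.), NaIO4, 2,6-lutidine, dioxane/H2O, rt
Reagents that add atoms: osmium tetroxide, O=[Os](=O)(=O)=O; sodium periodate, [Na+].[O-]I(=O)(=O)=O
Why: Lemieux–Johnson oxidation, in which catalytic dihydroxylation of the terminal alkene and periodate cleavage of diol 5 run in one flask and the lutidine buffer protects the acetal.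

Step 5
Reactants: 6 methyl 3-[3-methoxy-4-(methoxymethoxy)-5-(2-oxoethyl)phenyl]propanoate
Product: 7 2-[3-methoxy-5-(3-methoxy-3-oxopropyl)-2-(methoxymethoxy)phenyl]acetic acid
Conditions: NaClO2, NaH2PO4, 2-methyl-2-butene, t-BuOH/H2O, 0 °C → rt
Reagents that add atoms: sodium chlorite, [Na+].[O-]Cl=O
Why: Pinnick oxidation of the aldehyde, with the alkene scavenger removing hypochlorous acid before it can chlorinate the electron-rich ring.

Step 6
Reactants: 7 2-[3-methoxy-5-(3-methoxy-3-oxopropyl)-2-(methoxymethoxy)phenyl]acetic acid; 8 (R)-4-benzyl-2-oxazolidinone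
Product: 10 (R)-4-benzyl-3-{2-[3-methoxy-5-(3-methoxy-3-oxopropyl)-2-(methoxymethoxy)phenyl]acetyl}oxazolidin-2-one (ring C imide), via mixed pivalic anhydride 9 (not isolated)
Conditions: PivCl, Et3N, THF, −20 °C; then LiCl, 8, −20 °C → rt
Reagents that add atoms: pivaloyl chloride, CC(C)(C)C(Cl)=O (its acyl group is in 9 only and is lost again on the way to 10)
Why: N-acylation of the oxazolidinone through a mixed anhydride that is attacked at its less hindered arylacetyl carbonyl, under LiCl/Et3N activation that leaves the methyl ester alone.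

Step 7
Reactants: 11 vanillin
Product: 12 3-methoxy-4-(prop-2-enyloxy)benzaldehyde
Conditions: allyl bromide, K2CO3, acetone, reflux
Reagents that add atoms: allyl bromide, C=CCBr
Why: Williamson ether synthesis on the vanillin phenoxide.

Step 8
Reactants: 12 3-methoxy-4-(prop-2-enyloxy)benzaldehyde
Product: 13 4-hydroxy-3-methoxy-5-(prop-2-enyl)benzaldehyde (5-allylvanillin)
Conditions: N,N-diethylaniline, 200 °C
Reagents that add atoms: none
Why: Aromatic Claisen rearrangement to the single free ortho position, which places the future ring B acetic acid carbon next to the phenol.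

Step 9
Reactants: 13 4-hydroxy-3-methoxy-5-(prop-2-enyl)benzaldehyde
Product: 14 4-(benzyloxy)-3-methoxy-5-(prop-2-enyl)benzaldehyde
Conditions: BnBr, K2CO3, DMF, 60 °C
Reagents that add atoms: benzyl bromide, BrCc1ccccc1
Why: Williamson benzylation of the flanked phenol; the benzyl ether survives every step up to the hydrogenolysis of step 19.

Step 10
Reactants: 10 ring C imide; 14 4-(benzyloxy)-3-methoxy-5-(prop-2-enyl)benzaldehyde
Product: 16 (R)-4-benzyl-3-{(2R,3R)-3-[4-(benzyloxy)-3-methoxy-5-(prop-2-enyl)phenyl]-3-hydroxy-2-[3-methoxy-5-(3-methoxy-3-oxopropyl)-2-(methoxymethoxy)phenyl]propanoyl}oxazolidin-2-one (syn aldol adduct), via Z-dibutylboron enolate 15 (not isolated)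
Conditions: Bu2BOTf, iPr2NEt, CH2Cl2, 0 °C; 14, −78 → 0 °C; then pH 7 buffer, MeOH, H2O2, 0 °C
Reagents that add atoms: dibutylboron triflate, CCCCB(CCCC)OS(=O)(=O)C(F)(F)F (boron is in 15 only)
Why: Evans syn aldol, in which soft enolisation gives Z-enolate 15 and the aldehyde adds through a chair Zimmerman–Traxler transition state on the face away from the auxiliary benzyl group, setting the α-carbon (future C3') as R in the imide and the carbinol carbon as R, of which only the former has to last.

Step 11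
Reactants: 16 syn aldol adduct
Product: 17 (1R,2S)-1-[4-(benzyloxy)-3-methoxy-5-(prop-2-enyl)phenyl]-2-[5-(3-hydroxypropyl)-3-methoxy-2-(methoxymethoxy)phenyl]propane-1,3-diol
Conditions: LiBH4, THF/MeOH, 0 °C → rt
Reagents that add atoms: none
Why: Reductive cleavage of the N-acyl oxazolidinone by lithium borohydride gives the primary alcohol and returns the auxiliary, and the same hydride reduces the methyl ester to the hydroxypropyl chain without touching a stereocentre.

Step 12
Reactants: 17 the triol of step 11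
Product: 19 3-{(2R,3S)-2-[4-(benzyloxy)-3-methoxy-5-(prop-2-enyl)phenyl]-3-(hydroxymethyl)-7-methoxy-2,3-dihydro-1-benzofuran-5-yl}propan-1-ol (trans inner dihydrobenzofuran), via free phenol triol 18 (not isolated)
Conditions: 3 M aq. HCl, THF, 45 °C
Reagents that add atoms: none
Why: Aqueous acid hydrolyses the methoxymethyl acetal to phenol 18, the ring B benzylic alcohol (para to the benzyloxy group) ionises and the phenol closes the inner dihydrofuran 5-exo in an acid-promoted cycloetherification; because the benzylic C–O bond keeps re-ionising, C2' settles trans to the C3' hydroxymethyl group fixed in step 10, giving the 2R,3S ring.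

Step 13
Reactants: 19 trans inner dihydrobenzofuran
Product: 20 3-{(2R,3S)-3-(acetoxymethyl)-2-[4-(benzyloxy)-3-methoxy-5-(prop-2-enyl)phenyl]-7-methoxy-2,3-dihydro-1-benzofuran-5-yl}propyl acetate
Conditions: Ac2O, pyridine, DMAP (cat.), CH2Cl2, rt
Reagents that add atoms: acetic anhydride, CC(=O)OC(C)=O
Why: DMAP-catalysed acetylation of the two primary alcohols; the acetates withstand the oxidations, the acylation and the boron aldol and are removed by the hydride of step 18 without a step of their own.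

Step 14
Reactants: 20 the diacetate of step 13
Product: 22 3-{(2R,3S)-3-(acetoxymethyl)-2-[4-(benzyloxy)-3-methoxy-5-(2-oxoethyl)phenyl]-7-methoxy-2,3-dihydro-1-benzofuran-5-yl}propyl acetate, via vicinal diol 21 (not isolated)
Conditions: OsO4 (cat.), NaIO4, 2,6-lutidine, dioxane/H2O, rt
Reagents that add atoms: osmium tetroxide, O=[Os](=O)(=O)=O; sodium periodate, [Na+].[O-]I(=O)(=O)=O
Why: Lemieux–Johnson oxidation of the only alkene in the molecule, under buffered conditions that leave the acetates, the benzyl ether and the benzylic ring ether intact.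

Step 15
Reactants: 22 the arylacetaldehyde of step 14
Product: 23 2-{5-[(2R,3S)-3-(acetoxymethyl)-5-(3-acetoxypropyl)-7-methoxy-2,3-dihydro-1-benzofuran-2-yl]-2-(benzyloxy)-3-methoxyphenyl}acetic acid
Conditions: NaClO2, NaH2PO4, 2-methyl-2-butene, t-BuOH/H2O, 0 °C → rt
Reagents that add atoms: sodium chlorite, [Na+].[O-]Cl=O
Why: Pinnick oxidation, selective for the aldehyde in the presence of esters and electron-rich arenes.

Step 16
Reactants: 23 the arylacetic acid of step 15; 8 (R)-4-benzyl-2-oxazolidinone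
Product: 25 (R)-4-benzyl-3-(2-{5-[(2R,3S)-3-(acetoxymethyl)-5-(3-acetoxypropyl)-7-methoxy-2,3-dihydro-1-benzofuran-2-yl]-2-(benzyloxy)-3-methoxyphenyl}acetyl)oxazolidin-2-one (ring B imide), via mixed pivalic anhydride 24 (not isolated)
Conditions: PivCl, Et3N, THF, −20 °C; then LiCl, 8, −20 °C → rt
Reagents that add atoms: pivaloyl chloride, CC(C)(C)C(Cl)=O (its acyl group is in 24 only and is lost again on the way to 25)
Why: Mixed-anhydride N-acylation as in step 6, run without strong base so that the two acetates are not touched.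

Step 17
Reactants: 25 ring B imide; 26 4-(benzyloxy)-3-methoxybenzaldehyde (O-benzylvanillin)
Product: 28 (R)-4-benzyl-3-[(2R,3R)-2-{5-[(2R,3S)-3-(acetoxymethyl)-5-(3-acetoxypropyl)-7-methoxy-2,3-dihydro-1-benzofuran-2-yl]-2-(benzyloxy)-3-methoxyphenyl}-3-[4-(benzyloxy)-3-methoxyphenyl]-3-hydroxypropanoyl]oxazolidin-2-one (outer syn aldol adduct), via Z-dibutylboron enolate 27 (not isolated)
Conditions: Bu2BOTf, iPr2NEt, CH2Cl2, 0 °C; 26, −78 → 0 °C; then pH 7 buffer, MeOH, H2O2, 0 °C
Reagents that add atoms: dibutylboron triflate, CCCCB(CCCC)OS(=O)(=O)C(F)(F)F (boron is in 27 only)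
Why: Evans syn aldol, in which the auxiliary directs the aldehyde to one face of Z-enolate 27 through a chair Zimmerman–Traxler transition state and so fixes the α-carbon (future C3) as R in the imide, while the acetates are not enolised by the boron triflate/amine pair.

Step 18
Reactants: 28 outer syn aldol adduct
Product: 29 (1R,2S)-1-[4-(benzyloxy)-3-methoxyphenyl]-2-{2-(benzyloxy)-5-[(2R,3S)-3-(hydroxymethyl)-5-(3-hydroxypropyl)-7-methoxy-2,3-dihydro-1-benzofuran-2-yl]-3-methoxyphenyl}propane-1,3-diol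
Conditions: LiBH4 (excess), THF/MeOH, 0 °C → rt
Reagents that add atoms: none
Why: Reductive cleavage of the N-acyl oxazolidinone by lithium borohydride, which at room temperature also reduces off both acetates, so one operation exposes all four aliphatic hydroxyls and leaves C3 as S.

Step 19
Reactants: 29 the bis(benzyl ether) tetraol of step 18
Product: 30 (1R,2S)-1-(4-hydroxy-3-methoxyphenyl)-2-{2-hydroxy-5-[(2R,3S)-3-(hydroxymethyl)-5-(3-hydroxypropyl)-7-methoxy-2,3-dihydro-1-benzofuran-2-yl]-3-methoxyphenyl}propane-1,3-diol (seco precursor)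
Conditions: H2 (1 atm), 10% Pd/C, EtOAc/MeOH, rt
Reagents that add atoms: none
Why: Catalytic hydrogenolysis of the two aryl benzyl ethers, which cleave faster than the C2 benzylic alcohol or the cyclic benzylic ether, so a short run in neutral solvent should stop at the free bisphenol.

Step 20
Reactants: 30 seco precursor
Product: 32 4-[(2R,3S)-3-(hydroxymethyl)-5-[(2R,3S)-3-(hydroxymethyl)-5-(3-hydroxypropyl)-7-methoxy-2,3-dihydro-1-benzofuran-2-yl]-7-methoxy-2,3-dihydro-1-benzofuran-2-yl]-2-methoxyphenol (CNP0599161.1), via ring A para-quinone methide 31 (not isolated)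
Conditions: TsOH·H2O (0.2 equiv), THF, high dilution, 40 °C
Reagents that add atoms: none
Why: Acid protonates the C2 hydroxyl, water leaves with the push of the para-hydroxyl of ring A, and the resulting cation, the O-protonated form of quinone methide 31, is attacked at C2 by the ring B phenol oxygen to form O1–C2. The closest known reaction type is the acid-promoted cycloetherification of 1-aryl-2-(2-hydroxyaryl)propane-1,3-diols to trans-2-aryl-2,3-dihydrobenzofurans, the laboratory counterpart of phenylcoumaran formation from quinone methides. The outer dihydrofuran closes by 5-exo-trig addition to the exocyclic methide carbon; the C3 hydroxymethyl oxygen could only give an oxetane and the other hydroxyls are out of reach, so the phenol is the only productive internal nucleophile, and dilution holds back intermolecular capture. C2 is the one new stereocentre and is governed by C3 (S, from step 17) under thermodynamic control, because the O1–C2 bond re-ionises in the same acid and either C2 epimer of 30 and any cis ether drain to the trans 2R,3S ring with the aryl and hydroxymethyl groups on opposite faces. The step needs diastereoselection at C2 and retention elsewhere: C3 and C3' bear no leaving group and are not enolisable, and the inner C2'–O1' bond, which can open the same way, recloses to its own trans form.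

**Compound list**

1 | methyl 3-(4-hydroxy-3-methoxyphenyl)propanoate (methyl dihydroferulate) | COC(=O)CCc1ccc(O)c(OC)c1 | starting material
2 | methyl 3-[3-methoxy-4-(prop-2-enyloxy)phenyl]propanoate | COC(=O)CCc1ccc(OCC=C)c(OC)c1 | intermediate
3 | methyl 3-[4-hydroxy-3-methoxy-5-(prop-2-enyl)phenyl]propanoate | COC(=O)CCc1cc(CC=C)c(O)c(OC)c1 | intermediate
4 | methyl 3-[3-methoxy-4-(methoxymethoxy)-5-(prop-2-enyl)phenyl]propanoate | COC(=O)CCc1cc(CC=C)c(OCOC)c(OC)c1 | intermediate
5 | methyl 3-[3-(2,3-dihydroxypropyl)-5-methoxy-4-(methoxymethoxy)phenyl]propanoate (not isolated; both configurations at the carbinol carbon) | COC(=O)CCc1cc(CC(O)CO)c(OCOC)c(OC)c1 | intermediate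
6 | methyl 3-[3-methoxy-4-(methoxymethoxy)-5-(2-oxoethyl)phenyl]propanoate | COC(=O)CCc1cc(CC=O)c(OCOC)c(OC)c1 | intermediate
7 | 2-[3-methoxy-5-(3-methoxy-3-oxopropyl)-2-(methoxymethoxy)phenyl]acetic acid | COC(=O)CCc1cc(CC(O)=O)c(OCOC)c(OC)c1 | intermediate
8 | (R)-4-benzyl-2-oxazolidinone | O=C1N[C@H](Cc2ccccc2)CO1 | starting material
9 | mixed pivalic anhydride of 7 (not isolated) | COC(=O)CCc1cc(CC(=O)OC(=O)C(C)(C)C)c(OCOC)c(OC)c1 | intermediate
10 | (R)-4-benzyl-3-{2-[3-methoxy-5-(3-methoxy-3-oxopropyl)-2-(methoxymethoxy)phenyl]acetyl}oxazolidin-2-one (ring C imide) | COC(=O)CCc1cc(CC(=O)N2[C@H](Cc3ccccc3)COC2=O)c(OCOC)c(OC)c1 | intermediate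
11 | vanillin | COc1cc(C=O)ccc1O | starting material
12 | 3-methoxy-4-(prop-2-enyloxy)benzaldehyde | COc1cc(C=O)ccc1OCC=C | intermediate
13 | 4-hydroxy-3-methoxy-5-(prop-2-enyl)benzaldehyde | COc1cc(C=O)cc(CC=C)c1O | intermediate
14 | 4-(benzyloxy)-3-methoxy-5-(prop-2-enyl)benzaldehyde | COc1cc(C=O)cc(CC=C)c1OCc1ccccc1 | intermediate
15 | Z-dibutylboron enolate of 10 (not isolated) | CCCCB(CCCC)O/C(=C\c1cc(CCC(=O)OC)cc(OC)c1OCOC)N1[C@H](Cc2ccccc2)COC1=O | intermediate
16 | (R)-4-benzyl-3-{(2R,3R)-3-[4-(benzyloxy)-3-methoxy-5-(prop-2-enyl)phenyl]-3-hydroxy-2-[3-methoxy-5-(3-methoxy-3-oxopropyl)-2-(methoxymethoxy)phenyl]propanoyl}oxazolidin-2-one | O=C(N1[C@H](Cc2ccccc2)COC1=O)[C@H](c1cc(CCC(=O)OC)cc(OC)c1OCOC)[C@@H](O)c1cc(OC)c(OCc2ccccc2)c(CC=C)c1 | intermediate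
17 | (1R,2S)-1-[4-(benzyloxy)-3-methoxy-5-(prop-2-enyl)phenyl]-2-[5-(3-hydroxypropyl)-3-methoxy-2-(methoxymethoxy)phenyl]propane-1,3-diol | OC[C@H](c1cc(CCCO)cc(OC)c1OCOC)[C@@H](O)c1cc(OC)c(OCc2ccccc2)c(CC=C)c1 | intermediate
18 | (1R,2S)-1-[4-(benzyloxy)-3-methoxy-5-(prop-2-enyl)phenyl]-2-[2-hydroxy-5-(3-hydroxypropyl)-3-methoxyphenyl]propane-1,3-diol (not isolated) | OC[C@H](c1cc(CCCO)cc(OC)c1O)[C@@H](O)c1cc(OC)c(OCc2ccccc2)c(CC=C)c1 | intermediate
19 | 3-{(2R,3S)-2-[4-(benzyloxy)-3-methoxy-5-(prop-2-enyl)phenyl]-3-(hydroxymethyl)-7-methoxy-2,3-dihydro-1-benzofuran-5-yl}propan-1-ol | C=CCc1cc(cc(OC)c1OCc1ccccc1)[C@@H]1Oc2c(OC)cc(CCCO)cc2[C@H]1CO | intermediate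
20 | 3-{(2R,3S)-3-(acetoxymethyl)-2-[4-(benzyloxy)-3-methoxy-5-(prop-2-enyl)phenyl]-7-methoxy-2,3-dihydro-1-benzofuran-5-yl}propyl acetate | C=CCc1cc(cc(OC)c1OCc1ccccc1)[C@@H]1Oc2c(OC)cc(CCCOC(C)=O)cc2[C@H]1COC(C)=O | intermediate
21 | 3-{(2R,3S)-3-(acetoxymethyl)-2-[4-(benzyloxy)-3-(2,3-dihydroxypropyl)-5-methoxyphenyl]-7-methoxy-2,3-dihydro-1-benzofuran-5-yl}propyl acetate (not isolated; both configurations at the new carbinol carbon) | OCC(O)Cc1cc(cc(OC)c1OCc1ccccc1)[C@@H]1Oc2c(OC)cc(CCCOC(C)=O)cc2[C@H]1COC(C)=O | intermediate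
22 | 3-{(2R,3S)-3-(acetoxymethyl)-2-[4-(benzyloxy)-3-methoxy-5-(2-oxoethyl)phenyl]-7-methoxy-2,3-dihydro-1-benzofuran-5-yl}propyl acetate | O=CCc1cc(cc(OC)c1OCc1ccccc1)[C@@H]1Oc2c(OC)cc(CCCOC(C)=O)cc2[C@H]1COC(C)=O | intermediate
23 | 2-{5-[(2R,3S)-3-(acetoxymethyl)-5-(3-acetoxypropyl)-7-methoxy-2,3-dihydro-1-benzofuran-2-yl]-2-(benzyloxy)-3-methoxyphenyl}acetic acid | OC(=O)Cc1cc(cc(OC)c1OCc1ccccc1)[C@@H]1Oc2c(OC)cc(CCCOC(C)=O)cc2[C@H]1COC(C)=O | intermediate
24 | mixed pivalic anhydride of 23 (not isolated) | CC(C)(C)C(=O)OC(=O)Cc1cc(cc(OC)c1OCc1ccccc1)[C@@H]1Oc2c(OC)cc(CCCOC(C)=O)cc2[C@H]1COC(C)=O | intermediate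
25 | (R)-4-benzyl-3-(2-{5-[(2R,3S)-3-(acetoxymethyl)-5-(3-acetoxypropyl)-7-methoxy-2,3-dihydro-1-benzofuran-2-yl]-2-(benzyloxy)-3-methoxyphenyl}acetyl)oxazolidin-2-one (ring B imide) | O=C(Cc1cc(cc(OC)c1OCc1ccccc1)[C@@H]1Oc2c(OC)cc(CCCOC(C)=O)cc2[C@H]1COC(C)=O)N1[C@H](Cc2ccccc2)COC1=O | intermediate
26 | 4-(benzyloxy)-3-methoxybenzaldehyde (O-benzylvanillin) | COc1cc(C=O)ccc1OCc1ccccc1 | starting material
27 | Z-dibutylboron enolate of 25 (not isolated) | CCCCB(CCCC)O/C(=C\c1cc(cc(OC)c1OCc1ccccc1)[C@@H]1Oc2c(OC)cc(CCCOC(C)=O)cc2[C@H]1COC(C)=O)N1[C@H](Cc2ccccc2)COC1=O | intermediate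
28 | (R)-4-benzyl-3-[(2R,3R)-2-{5-[(2R,3S)-3-(acetoxymethyl)-5-(3-acetoxypropyl)-7-methoxy-2,3-dihydro-1-benzofuran-2-yl]-2-(benzyloxy)-3-methoxyphenyl}-3-[4-(benzyloxy)-3-methoxyphenyl]-3-hydroxypropanoyl]oxazolidin-2-one | O=C(N1[C@H](Cc2ccccc2)COC1=O)[C@H](c1cc(cc(OC)c1OCc1ccccc1)[C@@H]1Oc2c(OC)cc(CCCOC(C)=O)cc2[C@H]1COC(C)=O)[C@@H](O)c1ccc(OCc2ccccc2)c(OC)c1 | intermediate
29 | (1R,2S)-1-[4-(benzyloxy)-3-methoxyphenyl]-2-{2-(benzyloxy)-5-[(2R,3S)-3-(hydroxymethyl)-5-(3-hydroxypropyl)-7-methoxy-2,3-dihydro-1-benzofuran-2-yl]-3-methoxyphenyl}propane-1,3-diol | OC[C@H](c1cc(cc(OC)c1OCc1ccccc1)[C@@H]1Oc2c(OC)cc(CCCO)cc2[C@H]1CO)[C@@H](O)c1ccc(OCc2ccccc2)c(OC)c1 | intermediate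
30 | (1R,2S)-1-(4-hydroxy-3-methoxyphenyl)-2-{2-hydroxy-5-[(2R,3S)-3-(hydroxymethyl)-5-(3-hydroxypropyl)-7-methoxy-2,3-dihydro-1-benzofuran-2-yl]-3-methoxyphenyl}propane-1,3-diol (seco precursor) | COc1cc([C@H](O)[C@H](CO)c2cc([C@@H]3Oc4c(OC)cc(CCCO)cc4[C@H]3CO)cc(OC)c2O)ccc1O | intermediate
31 | ring A para-quinone methide of 30: 4-[(2S)-3-hydroxy-2-aryl-propylidene]-2-methoxycyclohexa-2,5-dien-1-one, aryl = the ring B/inner unit of 30 (not isolated; either alkene geometry) | COC1=CC(=C[C@H](CO)c2cc([C@@H]3Oc4c(OC)cc(CCCO)cc4[C@H]3CO)cc(OC)c2O)C=CC1=O | intermediate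
32 | 4-[(2R,3S)-3-(hydroxymethyl)-5-[(2R,3S)-3-(hydroxymethyl)-5-(3-hydroxypropyl)-7-methoxy-2,3-dihydro-1-benzofuran-2-yl]-7-methoxy-2,3-dihydro-1-benzofuran-2-yl]-2-methoxyphenol (CNP0599161.1) | COc1cc([C@@H]2Oc3c(OC)cc([C@@H]4Oc5c(OC)cc(CCCO)cc5[C@H]4CO)cc3[C@H]2CO)ccc1O | target

**Totals**

Total step count: 20.
Longest linear sequence: 17 steps (steps 1–6 and 10–20); steps 7–9 form the side branch to aldehyde 14.

**Steps most likely to fail**

Step 20 (key closure). The cation may lose the C3 proton or formaldehyde and end as a stilbene, or the inner ring may open and be diverted before the outer ring has closed. The fallback triggers the same O1–C2 closure from a phenoxide instead of by acid; it sets out from 30 and comes back at 32. Acetylation of 30 (Ac2O, pyridine, DMAP, CH2Cl2) should give the hexaacetate F1. K2CO3 in MeOH/THF at 0 °C should cleave the two aryl acetates first. The ring A phenoxide then expels the C2 acetate by 1,6-elimination to the quinone methide triacetate F2, and the ring B phenoxide adds 5-exo to give the ring-closed triacetate F3; neither is isolated. Continued methanolysis at rt removes the three alkyl acetates and should deliver 32. No acid is present, so the inner benzylic ether and the C3 hydrogen are not put at risk.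

Step 17 (outer aldol). Enolisation of the hindered α-aryl imide may be sluggish, facial selectivity may be poor, or the adduct may revert by retro-aldol during work-up. The fallback uses a titanium enolate of a thiazolidinethione imide; it sets out from 23 and comes back at 29. Coupling of 23 with (R)-4-benzylthiazolidine-2-thione (EDC·HCl, DMAP, CH2Cl2) should give the N-acyl thiazolidinethione F4. Enolisation with TiCl4, iPr2NEt and N-methyl-2-pyrrolidinone in CH2Cl2 and addition of 26 at −78 → 0 °C (the non-chelated mode, same facial sense as the boron aldol) should give the syn adduct F5. LiBH4 in THF/MeOH displaces the more labile thione auxiliary and removes the acetates, giving 29.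

Step 18 (global hydride cleavage). The lithium aldolate may fragment by retro-aldol or C3 may epimerise before hydride is delivered, and removal of the two acetates may stall. The fallback masks the aldol hydroxyl before reduction; it sets out from 28 and comes back at 29. TESOTf and 2,6-lutidine in CH2Cl2 at −78 °C should give the triethylsilyl ether F6. LiBH4 in THF/MeOH then cleaves the auxiliary and the acetates to the silyl ether triol F7, in which no alkoxide can trigger fragmentation. Bu4NF buffered with AcOH in THF removes the silyl group and gives 29.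

**Further compounds**

F1 | step 20 | hexaacetate of 30 | COc1cc([C@H](OC(C)=O)[C@H](COC(C)=O)c2cc([C@@H]3Oc4c(OC)cc(CCCOC(C)=O)cc4[C@H]3COC(C)=O)cc(OC)c2OC(C)=O)ccc1OC(C)=O
F2 | step 20 | ring A para-quinone methide triacetate with free ring B phenol (transient; either alkene geometry) | COC1=CC(=C[C@H](COC(C)=O)c2cc([C@@H]3Oc4c(OC)cc(CCCOC(C)=O)cc4[C@H]3COC(C)=O)cc(OC)c2O)C=CC1=O
F3 | step 20 | tri-O-acetate of 32 (three primary acetates, ring A phenol free) | COc1cc([C@@H]2Oc3c(OC)cc([C@@H]4Oc5c(OC)cc(CCCOC(C)=O)cc5[C@H]4COC(C)=O)cc3[C@H]2COC(C)=O)ccc1O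
F4 | step 17 | N-acyl (R)-4-benzylthiazolidine-2-thione of acid 23 | O=C(Cc1cc(cc(OC)c1OCc1ccccc1)[C@@H]1Oc2c(OC)cc(CCCOC(C)=O)cc2[C@H]1COC(C)=O)N1[C@H](Cc2ccccc2)CSC1=S
F5 | step 17 | (2R,3R) syn aldol adduct of F4 with 26 | O=C(N1[C@H](Cc2ccccc2)CSC1=S)[C@H](c1cc(cc(OC)c1OCc1ccccc1)[C@@H]1Oc2c(OC)cc(CCCOC(C)=O)cc2[C@H]1COC(C)=O)[C@@H](O)c1ccc(OCc2ccccc2)c(OC)c1
F6 | step 18 | triethylsilyl ether of aldol adduct 28 | O=C(N1[C@H](Cc2ccccc2)COC1=O)[C@H](c1cc(cc(OC)c1OCc1ccccc1)[C@@H]1Oc2c(OC)cc(CCCOC(C)=O)cc2[C@H]1COC(C)=O)[C@@H](O[Si](CC)(CC)CC)c1ccc(OCc2ccccc2)c(OC)c1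
F7 | step 18 | C2 triethylsilyl ether of 29 | OC[C@H](c1cc(cc(OC)c1OCc1ccccc1)[C@@H]1Oc2c(OC)cc(CCCO)cc2[C@H]1CO)[C@@H](O[Si](CC)(CC)CC)c1ccc(OCc2ccccc2)c(OC)c1
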